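**Retrosynthetic overview**

1. Target ⇐ oxidation of a lactol released from a tricyclic methyl acetal; the pyranone ring ⇐ intramolecular Mitsunobu O-alkylation (inversion) of an enol onto a (2S,3S)-3-hydroxy-2-methylbutanoyl chain.
2. Quaternary C8 ⇐ dearomative C-prenylation of a fully substituted acylphloroglucinol whose oxygen next to the side chain is locked in a temporary 2-methoxychroman (acetal) ring.
3. Acyl chain ⇐ aryllithium + (2S,3S)-aldehyde from ethyl (S)-3-hydroxybutanoate; cyclobutylmethyl arm ⇐ Negishi coupling with an iodide made from (1R,5R)-verbenone.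
4. Key C–C bond: intermolecular organocatalytic Michael (Friedel–Crafts-type) addition of 3,5-bis(methoxymethoxy)phenol to (E)-hex-2-enal, which sets the side-chain stereocentre and closes the acetal ring as a lactol.
5. Ring order: cyclobutane (in verbenone) and benzene ring (phloroglucinol) are bought; acetal ring formed first, carbocycle then dearomatised, pyranone ring closed, acetal ring opened last.

Assumption: the enol is taken in the tautomeric form of the given SMILES, and (1R,5R)-(+)-verbenone of high optical purity is taken as a purchasable terpene.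

Locants: target core is O1, C2, C3, C4(=O), C4a, C5(OH), C6 (hexanoic acid arm), C7(=O), C8 (quaternary), C8a. Compounds 17–29 are numbered as chromans built on the temporary acetal ring; their C4, C6 and C8 become the side-chain carbon, C8 and C4a of the target.

**Route**

Step 1
Reactants: 1 (1R,5R)-(+)-verbenone
Product: 3 (1R,3S)-3-acetyl-2,2-dimethylcyclobutane-1-carboxylic acid, via α-keto acid 2 (not isolated)
Conditions: RuCl3·xH2O (2 mol%), NaIO4 (4.2 equiv), CCl4/MeCN/H2O 2:2:3, 25 °C
Reagents that add atoms: sodium periodate, [Na+].[O-]I(=O)(=O)=O; water, O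
Why: RuO4 (regenerated by periodate) cleaves the enone C=C and the resulting α-keto acid loses CO2 by oxidative decarboxylation, while both ring stereocentres are carried over untouched from verbenone as the cis pair.

Step 2
Reactants: 3 cis-pinononic acid
Product: 4 methyl (1R,3S)-3-acetyl-2,2-dimethylcyclobutane-1-carboxylate
Conditions: MeI (1.5 equiv), K2CO3 (1.5 equiv), DMF, 25 °C
Reagents that add atoms: iodomethane, CI
Why: Carboxylate SN2 O-methylation under weakly basic conditions that do not epimerise the centre next to the acetyl group.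

Step 3
Reactants: 4 keto ester
Product: 5 methyl (1R,3R)-2,2-dimethyl-3-(prop-1-en-2-yl)cyclobutane-1-carboxylate
Conditions: Ph3PCH3Br (1.4 equiv), KOtBu (1.3 equiv), THF, 0 °C; then 4, 0 → 25 °C
Reagents that add atoms: methyltriphenylphosphonium bromide, C[P+](c1ccccc1)(c1ccccc1)c1ccccc1.[Br-]
Why: Wittig methylenation is selective for the ketone over the ester and, with the ylide preformed and no excess base, leaves the cis ring centres intact (the 3R label is only a priority change).

Step 4
Reactants: 5 isopropenyl ester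
Product: 6 [(1R,3R)-2,2-dimethyl-3-(prop-1-en-2-yl)cyclobutyl]methanol
Conditions: LiAlH4 (1.0 equiv), Et2O, 0 °C
Reagents that add atoms: none
Why: Hydride reduction of the ester to the primary alcohol, with no stereocentre touched.

Step 5
Reactants: 6 cyclobutylmethanol
Product: 7 (1R,3R)-1-(iodomethyl)-2,2-dimethyl-3-(prop-1-en-2-yl)cyclobutane
Conditions: PPh3 (1.3 equiv), I2 (1.3 equiv), imidazole (1.5 equiv), CH2Cl2, 0 → 25 °C
Reagents that add atoms: iodine, II
Why: Appel iodination goes by SN2 displacement at the primary carbon, so no cyclobutylcarbinyl cation (and no ring expansion) arises.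

Step 6
Reactants: 8 ethyl (S)-3-hydroxybutanoate
Product: 10 ethyl (2S,3S)-3-hydroxy-2-methylbutanoate, via dilithium enolate 9 (not isolated)
Conditions: LiN(iPr)2 (2.2 equiv), THF, −50 → −20 °C; then MeI (1.5 equiv), THF/DMPU, −78 → 0 °C
Reagents that add atoms: iodomethane, CI
Why: Fráter–Seebach alkylation, in which the lithium-chelated alkoxide enolate is methylated on the face opposite the C3 methyl group to give the anti (2S,3S) ester with about 95:5 selectivity.

Step 7
Reactants: 10 anti hydroxy ester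
Product: 11 ethyl (2S,3S)-3-[(tert-butyldimethylsilyl)oxy]-2-methylbutanoate
Conditions: TBSCl (1.2 equiv), imidazole (1.2 equiv), DMF, 25 °C
Reagents that add atoms: tert-butyldimethylsilyl chloride, CC(C)(C)[Si](C)(C)Cl
Why: Standard silylation blocks the secondary alcohol for the reduction and the aryllithium addition.

Step 8
Reactants: 11 silyl ether ester
Product: 12 (2S,3S)-3-[(tert-butyldimethylsilyl)oxy]-2-methylbutanal
Conditions: iBu2AlH (1.1 equiv), CH2Cl2, −78 °C
Reagents that add atoms: none
Why: Partial reduction stops at the aldehyde because the aluminium hemiacetal is stable at −78 °C until work-up, and the aldehyde is used at once to keep the α-centre.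

Step 9
Reactants: 13 phloroglucinol
Product: 14 3,5-bis(methoxymethoxy)phenol
Conditions: MOMCl (2.0 equiv), iPr2NEt (2.2 equiv), CH2Cl2/DMF, 0 → 25 °C; bis-ether separated from mono- and tris-ethers by chromatography
Reagents that add atoms: chloromethyl methyl ether, COCCl
Why: Williamson-type O-alkylation run to the statistical bis-ether, leaving one free phenol to steer the Michael step ortho and two MOM groups as lithiation directors.

Step 10
Reactants: 14 3,5-bis(methoxymethoxy)phenol; 15 (E)-hex-2-enal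
Product: 17 (4S)-5,7-bis(methoxymethoxy)-4-propylchroman-2-ol (lactol; C2 epimers), via open-chain aldehyde 16 (not isolated)
Conditions: 15 (1.2 equiv), (R)-2-[diphenyl(trimethylsilyloxy)methyl]pyrrolidine (20 mol%), PhCO2H (20 mol%), toluene, 0 → 25 °C
Reagents that add atoms: none
Why: Iminium activation of the enal and Friedel–Crafts-type Michael addition of the phenol ortho carbon (the key intermolecular C–C bond) from the face of the (E)-iminium not covered by the diphenyl(silyloxy)methyl group give the 3S aldehyde, which the neighbouring OH traps as the 4S lactol.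

Step 11
Reactants: 17 lactol
Product: 18 (4S)-2-methoxy-5,7-bis(methoxymethoxy)-4-propylchromane (C2 epimers)
Conditions: MeOH, pyridinium p-toluenesulfonate (10 mol%), 3 Å molecular sieves, 25 °C
Reagents that add atoms: methanol, CO
Why: Acid-catalysed acetalisation masks the lactol as a base-stable methyl acetal and keeps the phenolic oxygen next to the side chain tied up, which later decides the regiochemistry of pyranone closure.

Step 12
Reactants: 18 methyl acetal
Product: 20 (4S)-6-iodo-2-methoxy-5,7-bis(methoxymethoxy)-4-propylchromane, via aryllithium 19 (not isolated)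
Conditions: n-BuLi (1.15 equiv), THF, 0 °C, 1 h; then I2 (1.2 equiv), −78 → 0 °C
Reagents that add atoms: iodine, II
Why: Directed ortho-metalation picks the C–H between the two MOM ethers (doubly chelated, most acidic), so lithiation and iodine quench are selective for C6.

Step 13
Reactants: 7 cyclobutylmethyl iodide; 20 aryl iodide
Product: 23 (4S)-6-{[(1S,3R)-2,2-dimethyl-3-(prop-1-en-2-yl)cyclobutyl]methyl}-2-methoxy-5,7-bis(methoxymethoxy)-4-propylchromane, via alkyllithium 21 (not isolated), via alkylzinc chloride 22 (not isolated)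
Conditions: 7 (1.5 equiv), t-BuLi (3.1 equiv), Et2O/pentane, −78 °C; ZnCl2 (1.6 equiv, THF), −78 → 25 °C; then 20, Pd(OAc)2 (5 mol%), 2-dicyclohexylphosphino-2′,6′-dimethoxybiphenyl (10 mol%), THF, 50 °C
Reagents that add atoms: none
Why: Negishi coupling, with iodine–lithium exchange at −78 °C (no free radical, so no cyclobutylcarbinyl ring opening), transmetalation to zinc and palladium-catalysed sp3–sp2 coupling with the hindered aryl iodide; no stereocentre is involved.

Step 14
Reactants: 23 alkylated chroman; 12 (2S,3S)-aldehyde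
Product: 25 (2R,3S)-3-[(tert-butyldimethylsilyl)oxy]-2-methyl-1-(chroman-8-yl)butan-1-ol of 23 (C1 epimers), via aryllithium 24 (not isolated)
Conditions: n-BuLi (1.3 equiv), THF, 0 °C, 1 h; then 12 (1.5 equiv), −78 → −20 °C
Reagents that add atoms: none
Why: Second directed ortho-lithiation at the only aryl C–H left (between a MOM ether and the ring oxygen) and 1,2-addition to the aldehyde; the new carbinol centre is a mixture erased by the next oxidation, while the two chain centres come from 12.

Step 15
Reactants: 25 benzylic alcohol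
Product: 26 (2S,3S)-3-[(tert-butyldimethylsilyl)oxy]-2-methyl-1-(chroman-8-yl)butan-1-one of 23
Conditions: Dess–Martin periodinane (1.5 equiv), CH2Cl2, 0 → 25 °C
Reagents that add atoms: none
Why: Dess–Martin oxidation of the hindered benzylic alcohol under non-basic conditions, so the epimerisable α-methyl centre and the β-silyloxy group survive.

Step 16
Reactants: 26 protected aryl ketone
Product: 27 (2S,3S)-1-[(4S)-6-(cyclobutylmethyl)-5,7-dihydroxy-2-methoxy-4-propylchroman-8-yl]-3-hydroxy-2-methylbutan-1-one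
Conditions: HCl (0.5 M in MeOH), 30 °C
Reagents that add atoms: none
Why: Acid-catalysed methanolysis removes both MOM ethers (as dimethoxymethane) and the silyl ether, while the methyl acetal simply re-forms in methanol and the dilute acid at 30 °C leaves the isopropenyl group untouched.

Step 17
Reactants: 27 triol
Product: 29 (4S,6R)-6-(cyclobutylmethyl)-7-hydroxy-8-[(2S,3S)-3-hydroxy-2-methylbutanoyl]-2-methoxy-6-(3-methylbut-2-en-1-yl)-4-propyl-2,3,4,6-tetrahydro-5H-chromen-5-one, via dilithium bis-phenoxide 28 (not isolated)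
Conditions: LiN(SiMe3)2 (2.1 equiv), THF, −40 → 0 °C; then prenyl bromide (1.2 equiv), 0 °C
Reagents that add atoms: 1-bromo-3-methylbut-2-ene, CC(C)=CCBr
Why: Dearomative C-alkylation of an acylphloroglucinol dianion at the carbon between the two phenoxide oxygens (the other ring carbons are blocked), the product being trapped as a chelated enol; prenyl enters anti to the pseudo-axial 4-propyl group to give the 6R centre (C8 of the target, expected dr about 3:1), the minor epimer being removed by chromatography.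

Step 18
Reactants: 29 dearomatised enol
Product: 30 tricyclic pyranone methyl acetal (2R,3S,8R; target skeleton with the carboxyl carbon as a CH(OMe) acetal bonded to O5)
Conditions: PPh3 (1.5 equiv), diisopropyl azodicarboxylate (1.5 equiv), THF, 0 → 25 °C
Reagents that add atoms: none
Why: Intramolecular Mitsunobu etherification, in which the acidic enol OH (the only oxygen able to reach, the other flank being locked in the acetal) displaces the activated secondary alcohol with inversion to set C2 as R while C3 stays S, giving the cis-2,3-dimethylpyranone.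

Step 19
Reactants: 30 methyl acetal
Product: 31 tricyclic lactol (as 30 with OH in place of OMe)
Conditions: AcOH/THF/H2O 3:1:1, 40 °C
Reagents that add atoms: water, O
Why: Acid hydrolysis of the mixed acetal, eased by the vinylogous-ester character of its ring oxygen, frees the lactol, which is the ring-chain tautomer of the aldehyde with the 5-OH enol.

Step 20
Reactants: 31 lactol
Product: 32 target acid
Conditions: NaClO2 (3 equiv), NaH2PO4 (3 equiv), 2-methyl-2-butene (30 equiv), t-BuOH/H2O, 0 → 25 °C
Reagents that add atoms: sodium chlorite, [Na+].[O-]Cl=O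
Why: Pinnick oxidation of the aldehyde tautomer to the carboxylic acid, with excess 2-methyl-2-butene scavenging HOCl so the prenyl and isopropenyl groups and the enol are spared; no stereocentre changes.

**Compound list**

1 | (1R,5R)-(+)-verbenone | CC1=CC(=O)[C@@H]2C[C@H]1C2(C)C | starting material
2 | 2-[(1R,3S)-3-acetyl-2,2-dimethylcyclobutyl]-2-oxoacetic acid (not isolated) | CC(=O)[C@H]1C[C@@H](C(=O)C(=O)O)C1(C)C | intermediate
3 | (1R,3S)-3-acetyl-2,2-dimethylcyclobutane-1-carboxylic acid (cis-pinononic acid) | CC(=O)[C@H]1C[C@@H](C(=O)O)C1(C)C | intermediate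
4 | methyl (1R,3S)-3-acetyl-2,2-dimethylcyclobutane-1-carboxylate | CC(=O)[C@H]1C[C@@H](C(=O)OC)C1(C)C | intermediate
5 | methyl (1R,3R)-2,2-dimethyl-3-(prop-1-en-2-yl)cyclobutane-1-carboxylate | C=C(C)[C@H]1C[C@@H](C(=O)OC)C1(C)C | intermediate
6 | [(1R,3R)-2,2-dimethyl-3-(prop-1-en-2-yl)cyclobutyl]methanol | C=C(C)[C@H]1C[C@@H](CO)C1(C)C | intermediate
7 | (1R,3R)-1-(iodomethyl)-2,2-dimethyl-3-(prop-1-en-2-yl)cyclobutane | C=C(C)[C@H]1C[C@@H](CI)C1(C)C | intermediate
8 | ethyl (S)-3-hydroxybutanoate | C[C@H](O)CC(=O)OCC | starting material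
9 | dilithium alkoxide–ester enolate of 8 (not isolated) | C[C@H](O[Li])/C=C(\O[Li])OCC | intermediate
10 | ethyl (2S,3S)-3-hydroxy-2-methylbutanoate | C[C@H](O)[C@H](C)C(=O)OCC | intermediate
11 | ethyl (2S,3S)-3-[(tert-butyldimethylsilyl)oxy]-2-methylbutanoate | C[C@H](O[Si](C)(C)C(C)(C)C)[C@H](C)C(=O)OCC | intermediate
12 | (2S,3S)-3-[(tert-butyldimethylsilyl)oxy]-2-methylbutanal | C[C@H](O[Si](C)(C)C(C)(C)C)[C@H](C)C=O | intermediate
13 | phloroglucinol (benzene-1,3,5-triol) | Oc1cc(O)cc(O)c1 | starting material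
14 | 3,5-bis(methoxymethoxy)phenol | COCOc1cc(O)cc(OCOC)c1 | intermediate
15 | (E)-hex-2-enal | CCC/C=C/C=O | starting material
16 | (3S)-3-[2-hydroxy-4,6-bis(methoxymethoxy)phenyl]hexanal (not isolated) | O=CC[C@H](CCC)c1c(O)cc(OCOC)cc1OCOC | intermediate
17 | (4S)-5,7-bis(methoxymethoxy)-4-propylchroman-2-ol (C2 epimers) | OC1C[C@H](CCC)c2c(OCOC)cc(OCOC)cc2O1 | intermediate
18 | (4S)-2-methoxy-5,7-bis(methoxymethoxy)-4-propylchromane (C2 epimers) | COC1C[C@H](CCC)c2c(OCOC)cc(OCOC)cc2O1 | intermediate
19 | 6-lithio derivative of 18 (not isolated) | COC1C[C@H](CCC)c2c(OCOC)c([Li])c(OCOC)cc2O1 | intermediate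
20 | (4S)-6-iodo-2-methoxy-5,7-bis(methoxymethoxy)-4-propylchromane | COC1C[C@H](CCC)c2c(OCOC)c(I)c(OCOC)cc2O1 | intermediate
21 | {[(1R,3R)-2,2-dimethyl-3-(prop-1-en-2-yl)cyclobutyl]methyl}lithium (not isolated) | C=C(C)[C@H]1C[C@@H](C[Li])C1(C)C | intermediate
22 | {[(1R,3R)-2,2-dimethyl-3-(prop-1-en-2-yl)cyclobutyl]methyl}zinc chloride (not isolated) | C=C(C)[C@H]1C[C@@H](C[Zn]Cl)C1(C)C | intermediate
23 | (4S)-6-{[(1S,3R)-2,2-dimethyl-3-(prop-1-en-2-yl)cyclobutyl]methyl}-2-methoxy-5,7-bis(methoxymethoxy)-4-propylchromane | COC1C[C@H](CCC)c2c(OCOC)c(C[C@@H]3C[C@H](C(C)=C)C3(C)C)c(OCOC)cc2O1 | intermediate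
24 | 8-lithio derivative of 23 (not isolated) | COC1C[C@H](CCC)c2c(OCOC)c(C[C@@H]3C[C@H](C(C)=C)C3(C)C)c(OCOC)c([Li])c2O1 | intermediate
25 | (2R,3S)-3-[(tert-butyldimethylsilyl)oxy]-1-[(4S)-6-{[(1S,3R)-2,2-dimethyl-3-(prop-1-en-2-yl)cyclobutyl]methyl}-2-methoxy-5,7-bis(methoxymethoxy)-4-propylchroman-8-yl]-2-methylbutan-1-ol (C1 epimers) | COC1C[C@H](CCC)c2c(OCOC)c(C[C@@H]3C[C@H](C(C)=C)C3(C)C)c(OCOC)c(C(O)[C@@H](C)[C@H](C)O[Si](C)(C)C(C)(C)C)c2O1 | intermediate
26 | (2S,3S)-3-[(tert-butyldimethylsilyl)oxy]-1-[(4S)-6-{[(1S,3R)-2,2-dimethyl-3-(prop-1-en-2-yl)cyclobutyl]methyl}-2-methoxy-5,7-bis(methoxymethoxy)-4-propylchroman-8-yl]-2-methylbutan-1-one | COC1C[C@H](CCC)c2c(OCOC)c(C[C@@H]3C[C@H](C(C)=C)C3(C)C)c(OCOC)c(C(=O)[C@@H](C)[C@H](C)O[Si](C)(C)C(C)(C)C)c2O1 | intermediate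
27 | (2S,3S)-1-[(4S)-6-{[(1S,3R)-2,2-dimethyl-3-(prop-1-en-2-yl)cyclobutyl]methyl}-5,7-dihydroxy-2-methoxy-4-propylchroman-8-yl]-3-hydroxy-2-methylbutan-1-one | COC1C[C@H](CCC)c2c(O)c(C[C@@H]3C[C@H](C(C)=C)C3(C)C)c(O)c(C(=O)[C@@H](C)[C@H](C)O)c2O1 | intermediate
28 | dilithium 5,7-bis(phenoxide) of 27 (not isolated) | COC1C[C@H](CCC)c2c(O[Li])c(C[C@@H]3C[C@H](C(C)=C)C3(C)C)c(O[Li])c(C(=O)[C@@H](C)[C@H](C)O)c2O1 | intermediate
29 | (4S,6R)-6-{[(1S,3R)-2,2-dimethyl-3-(prop-1-en-2-yl)cyclobutyl]methyl}-7-hydroxy-8-[(2S,3S)-3-hydroxy-2-methylbutanoyl]-2-methoxy-6-(3-methylbut-2-en-1-yl)-4-propyl-2,3,4,6-tetrahydro-5H-chromen-5-one | C=C(C)[C@H]1C[C@@H](C[C@@]2(CC=C(C)C)C(=O)C3=C(OC(OC)C[C@@H]3CCC)C(C(=O)[C@@H](C)[C@H](C)O)=C2O)C1(C)C | intermediate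
30 | tricyclic pyranone methyl acetal: (2R,3S,8R)-8-{[(1S,3R)-2,2-dimethyl-3-(prop-1-en-2-yl)cyclobutyl]methyl}-2,3-dimethyl-8-(3-methylbut-2-en-1-yl)chromane-4,7-dione core whose O5 and C6 are bridged by CH(OMe)–CH2–(S)-CH(propyl) (acetal epimers) | C=C(C)[C@H]1C[C@@H](C[C@@]2(CC=C(C)C)C(=O)C3=C(OC(OC)C[C@@H]3CCC)C4=C2O[C@H](C)[C@H](C)C4=O)C1(C)C | intermediate
31 | tricyclic lactol: as 30 with OH in place of OMe at the acetal carbon (hemiacetal epimers) | C=C(C)[C@H]1C[C@@H](C[C@@]2(CC=C(C)C)C(=O)C3=C(OC(O)C[C@@H]3CCC)C4=C2O[C@H](C)[C@H](C)C4=O)C1(C)C | intermediate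
32 | (3S)-3-[(2R,3S,8R)-8-{[(1S,3R)-2,2-dimethyl-3-(prop-1-en-2-yl)cyclobutyl]methyl}-5-hydroxy-2,3-dimethyl-8-(3-methylbut-2-en-1-yl)-4,7-dioxo-3,4,7,8-tetrahydro-2H-chromen-6-yl]hexanoic acid | C=C(C)[C@H]1C[C@@H](C[C@@]2(CC=C(C)C)C(=O)C([C@@H](CCC)CC(=O)O)=C(O)C3=C2O[C@H](C)[C@H](C)C3=O)C1(C)C | target

**Step count and risks**

Total: 20 steps. Longest linear sequence: 13 steps (steps 1–5, then 13–20).

Most likely to fail, first: step 10. The arylation may give low ee or attack the carbon between the two MOM ethers. The fallback sets out from 13 and rejoins at 17, setting the side-chain centre by reduction instead. Pechmann condensation of 13 with ethyl 3-oxohexanoate (H2SO4, 25 °C) gives 5,7-dihydroxy-4-propyl-2H-chromen-2-one F1. MOMCl/iPr2NEt gives 5,7-bis(methoxymethoxy)-4-propyl-2H-chromen-2-one F2. Copper-hydride conjugate reduction (Cu(OAc)2, the DTBM-SEGPHOS enantiomer that gives 4S, (EtO)2MeSiH, t-BuOH, toluene) gives (4S)-5,7-bis(methoxymethoxy)-4-propylchroman-2-one F3. iBu2AlH (CH2Cl2, −78 °C) reduces it to lactol 17.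

Second: step 17. The substrate bias at the new quaternary centre is remote and may be weak, and O-prenylation may compete. The fallback sets out from 27 and rejoins at 29, delivering the prenyl group under catalyst control. Prenyl chloroformate/pyridine acylates the non-chelated 5-OH to give the 5-O-(3-methylbut-2-en-1-yl) carbonate of 27 F4. Pd2(dba)3 with the DACH-phenyl Trost ligand (enantiomer matched to the substrate in a two-run test) then ionises it, extrudes CO2 and recombines the prenyl unit at C6 inside the chiral pocket to give 29.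

Third: step 18. The activated β-hydroxy ketone may eliminate to the tigloyl ketone and then close unselectively by oxa-Michael addition. The fallback sets out from 27 and rejoins at 30, closing the pyranone before dearomatisation and bypassing 29. PPh3/diisopropyl azodicarboxylate cyclises the chelated 7-OH onto the side-chain carbinol with inversion to give the aromatic (2R,3S)-2,3-dimethylchromanone acetal F5. Its sodium phenoxide (NaH, toluene, prenyl bromide, 0 → 25 °C) is then C-prenylated at the cyclobutylmethyl-bearing ortho carbon to give 30.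

**Further compounds**

F1 | step 10 | 5,7-dihydroxy-4-propyl-2H-chromen-2-one | CCCC1=CC(=O)Oc2cc(O)cc(O)c12
F2 | step 10 | 5,7-bis(methoxymethoxy)-4-propyl-2H-chromen-2-one | CCCC1=CC(=O)Oc2cc(OCOC)cc(OCOC)c12
F3 | step 10 | (4S)-5,7-bis(methoxymethoxy)-4-propylchroman-2-one | O=C1C[C@H](CCC)c2c(OCOC)cc(OCOC)cc2O1
F4 | step 17 | 5-O-(3-methylbut-2-en-1-yl) carbonate of 27 | COC1C[C@H](CCC)c2c(OC(=O)OCC=C(C)C)c(C[C@@H]3C[C@H](C(C)=C)C3(C)C)c(O)c(C(=O)[C@@H](C)[C@H](C)O)c2O1
F5 | step 18 | aromatic (2R,3S)-2,3-dimethylchromanone acetal (27 cyclised through O7, 5-OH free) | COC1C[C@H](CCC)c2c(O)c(C[C@@H]3C[C@H](C(C)=C)C3(C)C)c4O[C@H](C)[C@H](C)C(=O)c4c2O1
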